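**Strategy.** The ladder core is numbered as follows: ring A is C1–C6 with the chain on C3; ring B is C1, C6, C7, C8; ring C is C7–C10; ring D is C9–C12. Everything rests on cutting ring C across its bonds C8–C9 and C7–C10. The feature exploited is that ring C consists only of four cis-fused methines, C7/C8 shared with ring B and C9/C10 shared with ring D, so it is the [2+2] adduct of two ring alkenes. One photocycloaddition of cyclopent-2-en-1-one to a cyclobutene makes both bonds, ring C and all four centres. The precursor is the chain-bearing cis-bicyclo[4.2.0]oct-7-ene holding rings A and B, C1, C3, C6 and the acetonide-masked glycerol ether.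

Key step: step 8

Reading of the target: all three ring fusions are cis, rings A/C are anti across ring B, rings B/D are anti across ring C, and the chain on C3 is cis to ring B (H3 on the same face as H1 and H6).

Assumption: the oxazaborolidinium salt from (R)-α,α-diphenylprolinol is taken to give the (1R,6R) adduct 7, by analogy with the facial sense recalled for acrylate-type dienophiles held by an α-C–H···O contact (not derived independently); if the opposite sense is found at 7, the (S)-catalyst is used with no other change.

Design remark: the glycerol 1,3-diol is carried as an isopropylidene acetal and is attached only after rings A and B are complete. The cycloaddition and hydrogenation therefore run on a simple chloroalkyl hydrocarbon, both photochemical steps are free of benzylic hydrogens and aryl chromophores, and the last step needs no metal catalyst after the sulfur-based decarboxylation.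

Remark on step 8: the enone adds in both orientations; the two regioisomers get adjacent numbers and are carried together until they converge at 30.

**Route**

Step 1
Reactants: 1 1-bromo-8-chlorooctane; 2 chloroprene (2-chlorobuta-1,3-diene)
Product: 4 2-(8-chlorooctyl)buta-1,3-diene, via 8-chlorooctylmagnesium bromide 3 (not isolated)
Conditions: Mg, THF, 35 °C; then 2 (1.5 equiv), NiCl2(Ph2PCH2CH2CH2PPh2) (2 mol %), THF, 0 °C to 40 °C
Reagents that add atoms: none
Why: Kumada–Corriu coupling, in which magnesium inserts into the C–Br bond and leaves the C–Cl bond alone, and the nickel catalyst joins the primary alkyl Grignard reagent to the vinylic chloride of chloroprene while the unactivated alkyl chloride stays inert; no stereocentre is formed.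

Step 2
Reactants: 5 3-bromocyclobutan-1-one
Product: 6 cyclobut-2-en-1-one
Conditions: n-Bu3N (1.1 equiv), neat, rt; vacuum transfer into a −78 °C trap; used at once as a CH2Cl2 solution
Reagents that add atoms: none
Why: Base-mediated β-elimination (dehydrobromination, E1cB) of the β-bromo ketone by a non-nucleophilic amine, the volatile enone being removed from the ammonium salt by vacuum transfer before it can oligomerise; no stereocentre is formed.

Step 3
Reactants: 4 2-(8-chlorooctyl)buta-1,3-diene; 6 cyclobut-2-en-1-one
Product: 7 (1R,6R)-3-(8-chlorooctyl)bicyclo[4.2.0]oct-3-en-7-one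
Conditions: 6 (1.5 equiv), oxazaborolidine from (R)-α,α-diphenylprolinol and o-tolylboronic acid (20 mol %), Tf2NH (16 mol %), CH2Cl2, −78 to −40 °C
Reagents that add atoms: none
Why: Enantioselective Diels–Alder reaction catalysed by a chiral oxazaborolidinium ion, in which the boron-bound strained enone is attacked suprafacially by the s-cis diene on the face left open by the catalyst's phenyl group, setting C1 and C6 as a cis pair in the (1R,6R) sense, while the diene terminus next to the alkyl branch (larger HOMO coefficient) bonds to the enone β-carbon and places the chain on C3; the minor C4 regioisomer, which would feed the antipodal series once the ketone is gone, is removed here by chromatography.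

Step 4
Reactants: 7 (1R,6R)-3-(8-chlorooctyl)bicyclo[4.2.0]oct-3-en-7-one
Product: 8 (1R,3S,6R)-3-(8-chlorooctyl)bicyclo[4.2.0]octan-7-one
Conditions: H2 (1 atm), 5% Pd/C, EtOAc, rt
Reagents that add atoms: none
Why: Heterogeneous catalytic hydrogenation, in which the folded cis-bicycle should sit on the metal with its convex face (the one carrying H1 and H6, turned away from the four-membered ring), so both hydrogens arrive syn from that side and C3 is set with the chain cis to the cyclobutanone, the ketone and the primary chloride being untouched.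

Step 5
Reactants: 8 (1R,3S,6R)-3-(8-chlorooctyl)bicyclo[4.2.0]octan-7-one
Product: 10 (1R,3S,6R)-3-(8-chlorooctyl)bicyclo[4.2.0]oct-7-en-7-yl trifluoromethanesulfonate, via potassium enolate 9 (not isolated)
Conditions: KHMDS (1.1 equiv), THF, −78 °C; then PhNTf2 (1.2 equiv), −78 to 0 °C
Reagents that add atoms: N-phenylbis(trifluoromethanesulfonimide) O=S(=O)(N(c1ccccc1)S(=O)(=O)C(F)(F)F)C(F)(F)F
Why: Kinetic enolisation followed by O-sulfonylation (enol triflate formation), in which the hindered amide base takes a proton from the C8 methylene and not the ring-fusion C6–H, whose enolate would put a double bond at the bridgehead of the four-membered ring, so the C7=C8 enol triflate forms and C1, C3 and C6 are untouched.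

Step 6
Reactants: 10 (1R,3S,6R)-3-(8-chlorooctyl)bicyclo[4.2.0]oct-7-en-7-yl trifluoromethanesulfonate
Product: 11 (1R,3S,6S)-3-(8-chlorooctyl)bicyclo[4.2.0]oct-7-ene
Conditions: Pd(OAc)2 (5 mol %), PPh3 (10 mol %), HCO2H (2 equiv), n-Bu3N (3 equiv), DMF, 50 °C
Reagents that add atoms: none
Why: Palladium-catalysed formate reduction of an enol triflate, in which zerovalent palladium inserts into the vinylic C–O bond, formate replaces triflate and loses CO2 to give a palladium hydride, and reductive elimination leaves the C7=C8 cyclobutene, the alkyl chloride and the three stereocentres being spectators.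

Step 7
Reactants: 11 (1R,3S,6S)-3-(8-chlorooctyl)bicyclo[4.2.0]oct-7-ene; 12 2,2-dimethyl-1,3-dioxan-5-ol
Product: 14 5-{8-[(1R,3S,6S)-bicyclo[4.2.0]oct-7-en-3-yl]octyloxy}-2,2-dimethyl-1,3-dioxane, via sodium 2,2-dimethyl-1,3-dioxan-5-olate 13 (not isolated)
Conditions: 12 (2 equiv), NaH (2.2 equiv), THF/DMF (3:1), 0 °C; then 11, Bu4NI (20 mol %), 55 °C
Reagents that add atoms: none
Why: Williamson ether synthesis, in which the secondary alkoxide displaces the primary halide by SN2 (iodide from in situ Finkelstein exchange being the actual leaving group), the base-stable cyclobutene and the remote stereocentres taking no part.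

Step 8
Reactants: 14 5-{8-[(1R,3S,6S)-bicyclo[4.2.0]oct-7-en-3-yl]octyloxy}-2,2-dimethyl-1,3-dioxane; 15 cyclopent-2-en-1-one
Product: 16 cis,anti,cis tetracyclic cyclopentanone with C=O attached to C10 and 17 its regioisomer with C=O attached to C9 (carried on together)
Conditions: hν (350 nm, Pyrex), 15 (8 equiv, added in portions), CH2Cl2, −40 °C
Reagents that add atoms: none
Why: This is an enone–alkene [2+2] photocycloaddition, the closest known case being the addition of cyclopentenone to cis-3,4-disubstituted cyclobutenes: excited cyclopentenone crosses to its triplet, which bonds through its α- or β-carbon to C7 or C8 of the strained cyclobutene to give a triplet 1,4-biradical that collapses after spin inversion. Ring C (C7–C8–C9–C10) is thus closed by intermolecular union of two two-carbon units, its second bond arising by recombination of the 1,4-biradical. C7 and C8 are set by the face of the cyclobutene that is attacked: the exo (convex) face, turned away from the ring-A methylenes C2 and C5, is the open one, so rings A and C should come out anti across ring B. C9 and C10 must be cis because a five-membered ring can only be cis-fused to a cyclobutane, and the biradical should close with the five-membered ring turned away from ring B, which gives the anti relationship across ring C. The step needs this exo/anti selectivity but no regioselectivity, since the carbonyl carbon is excised later and both orientations end in the same ring D. The cyclobutene is the only alkene present, and the substrate offers neither benzylic hydrogens nor absorption at 350 nm.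

Step 9
Reactants: 16 C10-side tetracyclic ketone; 17 C9-side tetracyclic ketone
Product: 22 C10-side α-diazo ketone and 23 C9-side α-diazo ketone, via C10-side lithium enolate 18 (not isolated), via C9-side lithium enolate 19 (not isolated), via C10-side trifluoroacetyl ketone 20 (not isolated), via C9-side trifluoroacetyl ketone 21 (not isolated)
Conditions: LiHMDS (1.1 equiv), THF, −78 °C; CF3CO2CH2CF3 (1.2 equiv); then 4-acetamidobenzenesulfonyl azide (1.5 equiv), Et3N (1.5 equiv), MeCN, rt
Reagents that add atoms: 4-acetamidobenzenesulfonyl azide CC(=O)Nc1ccc(cc1)S(=O)(=O)N=[N+]=[N-]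
Why: Detrifluoroacetylative (Regitz-type deacylative) diazo transfer, in which each ketone enolises kinetically toward its α′-methylene and not toward the cyclobutane ring-fusion methine, the enolate is C-acylated, and the activated 1,3-dicarbonyl takes the diazo group from the sulfonyl azide with loss of the trifluoroacetyl group as the N-acyl sulfonamide; the ring stereocentres are untouched.

Step 10
Reactants: 22 C10-side α-diazo ketone; 23 C9-side α-diazo ketone
Product: 26 ring-D C11 carboxylic acid and 27 ring-D C12 carboxylic acid (each epimeric at the carboxyl-bearing carbon), via C11 ketene 24 (not isolated), via C12 ketene 25 (not isolated)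
Conditions: hν (300 nm), THF/H2O (4:1), 0 °C
Reagents that add atoms: water O
Why: Photochemical Wolff rearrangement used as a ring contraction, in which loss of N2 with 1,2-shift of the ring-fusion carbon (C10 or C9, with retention) to the carbene carbon gives a cyclobutylidene ketene that water captures as the acid, so the five-membered ring becomes ring D; the carboxyl-bearing centre forms unselectively and is erased in the next step.

Step 11
Reactants: 26 ring-D C11 carboxylic acid; 27 ring-D C12 carboxylic acid
Product: 30 5-{8-[ladder hydrocarbon]octyloxy}-2,2-dimethyl-1,3-dioxane (acetonide of the target), via C11 Barton ester 28 (not isolated), via C12 Barton ester 29 (not isolated)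
Conditions: N-hydroxypyridine-2-thione (1.2 equiv), DCC (1.2 equiv), DMAP (10 mol %), CH2Cl2, 0 °C to rt, dark; then t-BuSH (20 equiv), hν (tungsten lamp), 0 °C
Reagents that add atoms: none
Why: Barton reductive decarboxylation, in which the O-acyl thiohydroxamate fragments in a radical chain to CO2 and a cyclobutyl radical at C11 or C12 that the large excess of thiol should reduce faster than the strained ladder can open by β-scission, so both regioisomeric acids converge on one hydrocarbon and the epimeric centre disappears.

Step 12
Reactants: 30 acetonide of the target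
Product: 31 2-{8-[ladder hydrocarbon]octyloxy}propane-1,3-diol (target, CNP0193334.1)
Conditions: p-TsOH·H2O (10 mol %), MeOH/H2O (9:1), rt
Reagents that add atoms: none
Why: Acid-catalysed acetal hydrolysis frees the 1,3-diol under conditions that leave the saturated ladder hydrocarbon and the dialkyl ether alone; no stereocentre is affected.

**Compound list**

1 | 1-bromo-8-chlorooctane | ClCCCCCCCCBr | starting material
2 | chloroprene (2-chlorobuta-1,3-diene) | C=CC(Cl)=C | starting material
3 | 8-chlorooctylmagnesium bromide | ClCCCCCCCC[Mg]Br | intermediate (not isolated)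
4 | 2-(8-chlorooctyl)buta-1,3-diene | C=CC(=C)CCCCCCCCCl | intermediate
5 | 3-bromocyclobutan-1-one | O=C1CC(Br)C1 | starting material
6 | cyclobut-2-en-1-one | O=C1C=CC1 | intermediate
7 | (1R,6R)-3-(8-chlorooctyl)bicyclo[4.2.0]oct-3-en-7-one (cis-fused) | ClCCCCCCCCC1=CC[C@@H]2[C@H](C1)CC2=O | intermediate
8 | (1R,3S,6R)-3-(8-chlorooctyl)bicyclo[4.2.0]octan-7-one (H1, H3, H6 all cis) | ClCCCCCCCC[C@H]1CC[C@@H]2[C@H](C1)CC2=O | intermediate
9 | potassium (1R,3S,6R)-3-(8-chlorooctyl)bicyclo[4.2.0]oct-7-en-7-olate | ClCCCCCCCC[C@H]1CC[C@@H]2[C@H](C1)C=C2[O-].[K+] | intermediate (not isolated)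
10 | (1R,3S,6R)-3-(8-chlorooctyl)bicyclo[4.2.0]oct-7-en-7-yl trifluoromethanesulfonate | ClCCCCCCCC[C@H]1CC[C@@H]2[C@H](C1)C=C2OS(=O)(=O)C(F)(F)F | intermediate
11 | (1R,3S,6S)-3-(8-chlorooctyl)bicyclo[4.2.0]oct-7-ene | ClCCCCCCCC[C@H]1CC[C@@H]2[C@H](C1)C=C2 | intermediate
12 | 2,2-dimethyl-1,3-dioxan-5-ol | CC1(C)OCC(O)CO1 | starting material
13 | sodium 2,2-dimethyl-1,3-dioxan-5-olate | CC1(C)OCC([O-])CO1.[Na+] | intermediate (not isolated)
14 | 5-{8-[(1R,3S,6S)-bicyclo[4.2.0]oct-7-en-3-yl]octyloxy}-2,2-dimethyl-1,3-dioxane (key-step precursor; chain cis to the four-membered ring) | CC4(C)OCC(CO4)OCCCCCCCC[C@H]1CC[C@@H]2[C@H](C1)C=C2 | intermediate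
15 | cyclopent-2-en-1-one | O=C1C=CCC1 | starting material
16 | cis,anti,cis tetracyclic cyclopentanone, C=O attached to C10 (rings A, B, C and a cyclopentanone fused at C9–C10; fusions cis; A/C anti; B/five-ring anti) | CC4(C)OCC(CO4)OCCCCCCCC[C@H]1CC[C@@H]2[C@H](C1)[C@H]1[C@@H]3CCC(=O)[C@@H]3[C@@H]21 | intermediate
17 | regioisomer of 16, C=O attached to C9 (same relative and absolute configuration) | CC4(C)OCC(CO4)OCCCCCCCC[C@H]1CC[C@@H]2[C@H](C1)[C@H]1[C@@H]3C(=O)CC[C@@H]3[C@@H]21 | intermediate
18 | lithium enolate of 16 (toward the α′-methylene) | CC4(C)OCC(CO4)OCCCCCCCC[C@H]1CC[C@@H]2[C@H](C1)[C@H]1[C@@H]3CC=C([O-])[C@@H]3[C@@H]21.[Li+] | intermediate (not isolated)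
19 | lithium enolate of 17 (toward the α′-methylene) | CC4(C)OCC(CO4)OCCCCCCCC[C@H]1CC[C@@H]2[C@H](C1)[C@H]1[C@@H]3C([O-])=CC[C@@H]3[C@@H]21.[Li+] | intermediate (not isolated)
20 | α′-trifluoroacetyl derivative of 16 (diketo tautomer drawn; α′-carbon undefined) | CC4(C)OCC(CO4)OCCCCCCCC[C@H]1CC[C@@H]2[C@H](C1)[C@H]1[C@@H]3CC(C(=O)C(F)(F)F)C(=O)[C@@H]3[C@@H]21 | intermediate (not isolated)
21 | α′-trifluoroacetyl derivative of 17 (diketo tautomer drawn; α′-carbon undefined) | CC4(C)OCC(CO4)OCCCCCCCC[C@H]1CC[C@@H]2[C@H](C1)[C@H]1[C@@H]3C(=O)C(C(=O)C(F)(F)F)C[C@@H]3[C@@H]21 | intermediate (not isolated)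
22 | α′-diazo ketone from 16 | CC4(C)OCC(CO4)OCCCCCCCC[C@H]1CC[C@@H]2[C@H](C1)[C@H]1[C@@H]3CC(=[N+]=[N-])C(=O)[C@@H]3[C@@H]21 | intermediate
23 | α′-diazo ketone from 17 | CC4(C)OCC(CO4)OCCCCCCCC[C@H]1CC[C@@H]2[C@H](C1)[C@H]1[C@@H]3C(=O)C(=[N+]=[N-])C[C@@H]3[C@@H]21 | intermediate
24 | ring-D ketene at C11 (from 22) | CC4(C)OCC(CO4)OCCCCCCCC[C@H]1CC[C@@H]2[C@H](C1)[C@H]1[C@@H]3CC(=C=O)[C@@H]3[C@@H]21 | intermediate (not isolated)
25 | ring-D ketene at C12 (from 23) | CC4(C)OCC(CO4)OCCCCCCCC[C@H]1CC[C@@H]2[C@H](C1)[C@H]1[C@@H]3C(=C=O)C[C@@H]3[C@@H]21 | intermediate (not isolated)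
26 | ladder C11-carboxylic acid (epimers at C11; all other centres as in the target) | CC4(C)OCC(CO4)OCCCCCCCC[C@H]1CC[C@@H]2[C@H](C1)[C@H]1[C@@H]3CC(C(=O)O)[C@@H]3[C@@H]21 | intermediate
27 | ladder C12-carboxylic acid (epimers at C12; all other centres as in the target) | CC4(C)OCC(CO4)OCCCCCCCC[C@H]1CC[C@@H]2[C@H](C1)[C@H]1[C@@H]3C(C(=O)O)C[C@@H]3[C@@H]21 | intermediate
28 | O-acyl thiohydroxamate (Barton ester) of 26 | CC4(C)OCC(CO4)OCCCCCCCC[C@H]1CC[C@@H]2[C@H](C1)[C@H]1[C@@H]3CC(C(=O)On5ccccc5=S)[C@@H]3[C@@H]21 | intermediate (not isolated)
29 | O-acyl thiohydroxamate (Barton ester) of 27 | CC4(C)OCC(CO4)OCCCCCCCC[C@H]1CC[C@@H]2[C@H](C1)[C@H]1[C@@H]3C(C(=O)On5ccccc5=S)C[C@@H]3[C@@H]21 | intermediate (not isolated)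
30 | acetonide of the target: 5-{8-[ladder hydrocarbon]octyloxy}-2,2-dimethyl-1,3-dioxane (fusions cis; A/C and B/D anti; chain cis to ring B) | CC4(C)OCC(CO4)OCCCCCCCC[C@H]1CC[C@@H]2[C@H](C1)[C@H]1[C@@H]3CC[C@@H]3[C@@H]21 | intermediate
31 | 2-{8-[ladder hydrocarbon]octyloxy}propane-1,3-diol, CNP0193334.1 | OCC(CO)OCCCCCCCC[C@H]1CC[C@@H]2[C@H](C1)[C@H]1[C@@H]3CC[C@@H]3[C@@H]21 | target

**Step count.** Total: 12 steps. Longest linear sequence: 11 steps (steps 1, 3–12; the branch through step 2 is equally long).

**Steps most likely to fail**

Step 3. The catalysed cycloaddition may show weak enantiofacial or para/meta discrimination, or cyclobutenone may oligomerise before it is consumed. The fallback sets out from 4 and 6: the uncatalysed cycloaddition (CH2Cl2, rt), which this strained enone undergoes readily with simple dienes, gives racemic material, that is 7 together with its mirror image (1S,6S)-3-(8-chlorooctyl)bicyclo[4.2.0]oct-3-en-7-one F1. After removal of the C4 regioisomer on silica, the enantiomers are parted by preparative supercritical-fluid chromatography on a polysaccharide chiral phase. The route is rejoined at 7.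

Step 4. Facial discrimination at C3=C4 on the metal surface may be insufficient, giving C3 epimers. The fallback sets out from 7 and amplifies the bias with a temporary shielding group. Hydride reduction from the exo face of the cyclobutanone (NaBH4, MeOH, −20 °C) gives the endo alcohol (1R,6R,7S)-3-(8-chlorooctyl)bicyclo[4.2.0]oct-3-en-7-ol F2. Silylation (TIPSOTf, 2,6-lutidine) gives its triisopropylsilyl ether F3, whose bulky endo substituent lies over the concave face of ring A. Hydrogenation as in step 4 then gives the saturated silyl ether F4. Fluoride (Bu4NF, THF) frees the alcohol (1R,3S,6R,7S)-3-(8-chlorooctyl)bicyclo[4.2.0]octan-7-ol F5, and Dess–Martin oxidation returns to the route at 8.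

Step 8. The excited enone may be consumed by self-dimerisation, or exo/anti control may erode, so that little cis,anti,cis adduct is obtained. The fallback sets out from 14 and closes ring C with ring D already in place. A copper-catalysed [2+2] photocycloaddition (Salomon–Kochi reaction; (CuOTf)2·C6H6, 254 nm, Et2O) is run with a large excess of cyclobutene F6, which is made from bromocyclobutane with KOtBu in DMSO. Addition to the exo face of the fused cyclobutene should give the ladder directly. This replaces steps 8–11 and returns to the route at 30.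

Further compounds
F1 | step 3 | (1S,6S)-3-(8-chlorooctyl)bicyclo[4.2.0]oct-3-en-7-one (enantiomer of 7) | ClCCCCCCCCC1=CC[C@H]2[C@@H](C1)CC2=O
F2 | step 4 | (1R,6R,7S)-3-(8-chlorooctyl)bicyclo[4.2.0]oct-3-en-7-ol (endo alcohol) | ClCCCCCCCCC1=CC[C@@H]2[C@H](C1)C[C@@H]2O
F3 | step 4 | (1R,6R,7S)-3-(8-chlorooctyl)-7-(triisopropylsilyloxy)bicyclo[4.2.0]oct-3-ene | ClCCCCCCCCC1=CC[C@@H]2[C@H](C1)C[C@@H]2O[Si](C(C)C)(C(C)C)C(C)C
F4 | step 4 | (1R,3S,6R,7S)-3-(8-chlorooctyl)-7-(triisopropylsilyloxy)bicyclo[4.2.0]octane | ClCCCCCCCC[C@H]1CC[C@@H]2[C@H](C1)C[C@@H]2O[Si](C(C)C)(C(C)C)C(C)C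
F5 | step 4 | (1R,3S,6R,7S)-3-(8-chlorooctyl)bicyclo[4.2.0]octan-7-ol | ClCCCCCCCC[C@H]1CC[C@@H]2[C@H](C1)C[C@@H]2O
F6 | step 8 | cyclobutene | C1=CCC1
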